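## Analysis of the target

The target 15 is a (2S)-flavanone, a 2-phenylchroman-4-one with an unsubstituted phenyl ring B and a fully substituted ring A: C5 carries a hydroxyl hydrogen-bonded to the C4 ketone, C7 a methoxy group, and C6 and C8 two identical carbon arms. Each arm is a 2-hydroxybenzyl group whose arene carries at C5'', para to its hydroxyl, a second 2-hydroxybenzyl group, so the molecule holds four diarylmethane methylenes, five free phenols and one methyl ether. C2 is the only stereocentre, so there is no relative configuration to control. It is, however, benzylic, bonded to O1 and β to the ketone, so base opens ring C to the 2'-hydroxychalcone and recloses it as the racemate, and forcing hydrogenolysis can cut C2–O1. The electron-rich phenols and diarylmethanes are sensitive to oxidants and to strong acid, and the product must end with exactly one O-methyl group. The difficulty is to attach two large arms at defined carbons of ring A and, on each arm ring, at the carbon ortho to its hydroxyl, in chemistry where every hydroxybenzylated product is again a nucleophile and oligomerisation is the usual outcome. The strategy rests on one feature: the C6 methylene is ortho to the C5 oxygen, the C8 methylene is ortho to the C8a oxygen (O1), and each methylene ends at an arm carbon C1'' that is ortho to C2''–OH on a ring whose para carbon C5'' is already substituted. That is the pattern left when an ortho-quinone methide of ring A is attacked by the ortho carbon of a para-blocked phenol. In the open acetophenone form, ring A also has a mirror plane through C1' and C4', so both arms can be attached in one operation and ring C can close on either hydroxyl with the same result.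

## Retrosynthetic reasoning

**15 ⇒ 14.** The last disconnection cuts the two O–CH2Ph bonds on the outer arm rings. Only these two phenols need masking: a free hydroxyl there would give a second ring able to bind magnesium and be alkylated in the key step. Benzyl is chosen because it leaves under neutral conditions that cannot open ring C. The forward step has to cleave two primary benzyl ethers while sparing the ring-bound benzylic C2–O1 bond and the C4 ketone.

**14 ⇒ 12 + 13.** The bond between C2 and ring B is cut, which leads back to the flat chromone 12 and phenylboronic acid 13. Cutting here places the only stereocentre in the next-to-last step, under catalyst control, with nothing basic afterwards. The forward reaction must deliver phenyl to the Re face of C2 (priorities O1 > C3 > H) and must tolerate three free phenols.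

**12 ⇒ 10 (through 11).** O1–C2 and C2–C3 are cut, removing the one-carbon unit C2 and leading back to the methyl ketone 10 by way of its enaminone 11. Because the two hydroxyls flanking the acyl group of 10 are related by the mirror plane, ring closure has no regiochemical question. The forward step must add one carbon to the acetyl group and close the pyranone without methylating a phenol.

**10 ⇒ 2 + 5 (through 6, 7, 8 and 9).** Both CH2–C1'' bonds are cut. The cut is made on the arm side of each methylene, not the ring-A side, so that ring A becomes the electrophile: the bis-Mannich base 2 is a latent twofold ortho-quinone methide (7, then 9 after the first arm is on as 8), and the arm is the nucleophile, the magnesium phenolate 6 of phenol 5. This inverts the usual polarity of hydroxybenzylation. No arm quinone methide exists that could polymerise or over-alkylate ring A, and the symmetric, simple partner carries the reactive function. The forward reaction has to form two C–C bonds at the ortho carbon of 5, not at its oxygen and not on its benzyl-ether ring.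

**2 ⇒ 1.** The two ring-A–CH2 bonds are cut, leading back to commercial 2',6'-dihydroxy-4'-methoxyacetophenone 1. C3' and C5' are its only free ring positions and both are strongly activated, so a twofold aminomethylation needs no control element.

**5 ⇒ 3 + 4.** The aryl–CH2 bond of the diarylmethane is cut between the benzylic carbon of bromide 3 and the ipso carbon of boronic acid 4. The position of boron fixes the hydroxyl para to the new bond, so the para-blocked phenol needed by the key step is obtained without any aromatic substitution on a phenol.

## Alternatives that were turned down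

**Alternative 1:** The two C5''–CH2 bonds between the inner arm rings and the outer oxygenated benzyl groups are cut late, on the intact flavanone. In the forward step both aryl bromides of (2S)-6,8-bis(5-bromo-2-methoxymethoxybenzyl)-5-hydroxy-7-methoxyflavanone A1 would be joined to 2-(methoxymethoxy)benzyl chloride A2 by nickel-catalysed cross-electrophile coupling (NiI2, a 2,2'-bipyridine ligand, zinc as reductant) to give A3.
- For it: the site of each outer benzyl group is fixed by a halogen, the outer rings could be varied at the very end, and no organometallic partner has to be prepared.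
- Against it: the C2 stereocentre and the 5-hydroxy-4-keto chelate would pass twice through a reducing, Lewis-acidic medium in a warm amide solvent, where retro-oxa-Michael racemisation and hydrodehalogenation are open pathways. Reductive homocoupling of A2 competes, and both couplings must succeed on one molecule. The acetal groups must finally be removed with acid from a flavanone full of electron-rich diarylmethanes.
- Above all, A1 still requires ring A to be benzylated at both C6 and C8, so the central problem is not removed and the step count grows.
- Comparison: on regiochemical certainty at C5'' it is as strong as the chosen route, which secures the same point by the position of boron in 4, and it is stronger for late diversification. The chosen route offers in exchange a shorter sequence in which the stereocentre never meets a reductive metal step.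

**Alternative 2:** The C4a–C5 bond of ring A is cut and the ring is traced to a polyketide-like chain stored as the pyranone A4, which carries both arms, the methoxy group and a 2-oxo-4-phenylbut-3-enyl side chain. In the forward step Mg(OMe)2 would open the lactone of A4, and the methylene flanked by two ketones would attack the liberated ester carbonyl and aromatise to the chalcone A5.
- For it: the logic mirrors biosynthesis, ring A emerges with all six substituents and the cinnamoyl chain in place, and no aromatic substitution selectivity arises.
- Against it: A4 is itself a fully substituted heterocycle whose C3 and C5 must each receive a large arm, and C5 of a pyranone is a poor nucleophile, so the difficulty is moved and not solved. The Claisen closure must take place between two bulky benzylic groups while methoxide can add to the enone. The stereocentre would then have to come from an asymmetric oxa-Michael closure of a 2',6'-dihydroxychalcone, which is reversible and weakly biased for unactivated chalcones.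
- Comparison: it is stronger in that all arm phenols are protected and no phenol-versus-phenol selectivity is asked for. The chosen route takes ring A from a commercial compound and only has to make two C–C bonds on it.

**Alternative 3:** Three bonds of ring A are cut and the ring is assembled by a Danheiser benzannulation from the arm-bearing silyloxycyclobutenone A6 and the arm-bearing methoxyalkyne A7. On heating, A6 would open to a vinylketene, add to A7 in a (2+2) sense, reopen by a 4π process and close by 6π electrocyclisation to the phenol A8.
- For it: the substitution pattern is dictated by the mechanism, the three oxygens come out differentiated (hydroxyl, methyl ether, silyl ether), and the two arms are united convergently.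
- Against it: A8 lacks the acyl carbon on C4a, so the last ring CH, squeezed between two oxygens, must later be acylated in the presence of four other electron-rich arenes. The differentiation of the oxygens has no value here because C5–O and C8a–O are equivalent in the open form. A6 and A7 are each multistep compounds that carry a prebuilt arm made by a different route.
- Comparison: it is stronger in mechanistic certainty of the ring-A pattern. The chosen route uses the symmetry of ring A instead and reaches the same carbon skeleton in far fewer steps.

Key step: step 3

Assumption: the pyridine-oxazoline catalyst is taken to show the same facial preference on the chromone as on β-substituted cyclic enones, which makes the (R)-ligand the one that gives the (2S)-flavanone; if the preference is the opposite, the (S)-ligand is used instead.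

## Route

Step 1
Reactants: 1 2',6'-dihydroxy-4'-methoxyacetophenone
Product: 2 2',6'-dihydroxy-4'-methoxy-3',5'-bis(dimethylaminomethyl)acetophenone
Conditions: Me2N=CH2+ I− (2.3 equiv), K2CO3 (2.5 equiv), CH2Cl2, 0 °C to rt
Reagents that add atoms: dimethylmethyleneiminium iodide, C=[N+](C)C.[I-]
Why: Aromatic Mannich reaction with a preformed iminium ion: C3' and C5' are the only free ring carbons, each ortho to a hydroxyl and to the methoxy group, so the ring reacts twice much faster than the hydrogen-bonded acetyl group can enolise; K2CO3 takes up the acid so the product amines stay unprotonated.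

Step 2
Reactants: 3 2-benzyloxybenzyl bromide; 4 4-hydroxyphenylboronic acid
Product: 5 4-(2-benzyloxybenzyl)phenol
Conditions: Pd(PPh3)4 (3 mol %), Na2CO3 (2 M aq, 2 equiv), DME, 80 °C, 3 added slowly
Reagents that add atoms: none
Why: Suzuki–Miyaura coupling of a benzylic bromide: oxidative addition of the activated C–Br bond to zerovalent palladium is fast and the benzylpalladium species has no β-hydrogen, so the diarylmethane forms with the hydroxyl already para to the new bond; slow addition of 3 keeps O-benzylation of the phenol in the background.

Step 3
Reactants: 2 2',6'-dihydroxy-4'-methoxy-3',5'-bis(dimethylaminomethyl)acetophenone; 5 4-(2-benzyloxybenzyl)phenol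
Product: 10 2',6'-dihydroxy-4'-methoxy-3',5'-bis[2-hydroxy-5-(2-benzyloxybenzyl)benzyl]acetophenone, via bromomagnesium phenolate 6 (not isolated), via first ortho-quinone methide 7 (not isolated), via mono-arylmethyl Mannich base 8 (not isolated), via second ortho-quinone methide 9 (not isolated)
Conditions: 5 (6 equiv), EtMgBr (5.5 equiv), Et2O, 0 °C to rt; solvent exchange to toluene; 2 (1 equiv), 110 °C, N2 sweep; 1 M HCl work-up
Reagents that add atoms: none
Why: The step joins ortho-quinone methide release from a phenolic Mannich base with ortho-specific C-alkylation of a magnesium phenolate; the closest known reaction type is the ortho-hydroxybenzylation of bromomagnesium phenolates by quinone methides from salicyl alcohols in hot non-polar solvent. Two equivalents of 6 are spent on the acidic chelated hydroxyls of 2, which is why 6 is in large excess, and EtMgBr is kept below the amount of 5 so that no free Grignard reagent can attack the acetyl group or transfer ethyl to a quinone methide. On heating, the ring-A phenolate expels the dimethylamino group of one arm (E1cB-type, helped by magnesium coordination and by a proton from free 5) to give 7, and the volatile amine leaves the hot toluene so the elimination cannot reverse. 6 binds the carbonyl oxygen of 7 through magnesium and delivers its ortho carbon to the exocyclic CH2 through a six-membered array; tautomerisation of the resulting cyclohexadienone restores both arenes and gives 8, and the same sequence through 9 gives 10. No ring is closed and no stereocentre is formed. The selectivity needed is C- over O-alkylation and reaction on the phenolic ring only: magnesium chelation in toluene directs attack to the ortho carbon, the para carbon of 5 is blocked by the diarylmethane link, and the benzyl-ether ring cannot bind magnesium. Bridging of two quinone methides by one arm phenol through its second ortho carbon is suppressed statistically by the excess of 6, which is recovered as 5.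

Step 4
Reactants: 10 2',6'-dihydroxy-4'-methoxy-3',5'-bis[2-hydroxy-5-(2-benzyloxybenzyl)benzyl]acetophenone
Product: 12 5-hydroxy-7-methoxy-6,8-bis[2-hydroxy-5-(2-benzyloxybenzyl)benzyl]-4H-chromen-4-one, via enaminone 11 (not isolated)
Conditions: Me2NCH(OMe)2 (2.5 equiv), toluene, 80 °C; evaporate; aq HCl, CH2Cl2, 40 °C
Reagents that add atoms: N,N-dimethylformamide dimethyl acetal, COC(OC)N(C)C
Why: Enaminone route to chromones: the amide acetal condenses with the methyl ketone to the vinylogous amide 11, and acid then promotes addition of an ortho hydroxyl to the β-carbon and loss of Me2NH to close the pyranone ring. The two hydroxyls flanking the acyl group are equivalent by symmetry, so only one chromone can form, and the moderate temperature limits methyl transfer from the acetal to the phenols.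

Step 5
Reactants: 12 5-hydroxy-7-methoxy-6,8-bis[2-hydroxy-5-(2-benzyloxybenzyl)benzyl]-4H-chromen-4-one; 13 phenylboronic acid
Product: 14 (2S)-5-hydroxy-7-methoxy-6,8-bis[2-hydroxy-5-(2-benzyloxybenzyl)benzyl]-2-phenylchroman-4-one
Conditions: 13 (3 equiv), Pd(OCOCF3)2 (10 mol %), (R)-4-tert-butyl-2-(pyridin-2-yl)-4,5-dihydrooxazole (12 mol %), NH4PF6 (30 mol %), H2O (5 equiv), ClCH2CH2Cl, 60 °C
Reagents that add atoms: none
Why: Palladium-catalysed enantioselective conjugate addition of an arylboronic acid to a chromone: transmetalation gives a cationic phenyl–palladium complex of the pyridine-oxazoline, the C2=C3 bond inserts into the Pd–Ph bond, and water protonates the palladium enolate, so no β-hydride elimination to the flavone occurs. The tert-butyl group of the ligand shields one face of the bound enone so that phenyl is delivered to the Re face of C2, which sets the (2S) centre; the neutral to weakly acidic medium keeps ring C closed.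

Step 6
Reactants: 14 (2S)-5-hydroxy-7-methoxy-6,8-bis[2-hydroxy-5-(2-benzyloxybenzyl)benzyl]-2-phenylchroman-4-one
Product: 15 5''-(2''''-hydroxybenzyl)uvarinol, (2S)-5-hydroxy-7-methoxy-6,8-bis[2-hydroxy-5-(2-hydroxybenzyl)benzyl]-2-phenylchroman-4-one
Conditions: H2 (1 atm), Pd/C (10 wt % Pd), EtOAc/MeOH, rt
Reagents that add atoms: none
Why: Hydrogenolysis of aryl benzyl ethers on palladium under neutral conditions: the primary benzylic C–O bonds of the two ethers are cleaved much faster than the secondary ring-bound C2–O1 bond or the chelated C4 ketone, and with no base present the C2 configuration is retained.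

## Compound list

1 | 2',6'-dihydroxy-4'-methoxyacetophenone | CC(=O)c1c(O)cc(OC)cc1O | starting material
2 | 2',6'-dihydroxy-4'-methoxy-3',5'-bis(dimethylaminomethyl)acetophenone | CC(=O)c1c(O)c(CN(C)C)c(OC)c(CN(C)C)c1O | intermediate
3 | 2-benzyloxybenzyl bromide | BrCc1ccccc1OCc1ccccc1 | starting material
4 | 4-hydroxyphenylboronic acid | OB(O)c1ccc(O)cc1 | starting material
5 | 4-(2-benzyloxybenzyl)phenol | Oc1ccc(Cc2ccccc2OCc2ccccc2)cc1 | intermediate
6 | bromomagnesium 4-(2-benzyloxybenzyl)phenolate | Br[Mg]Oc1ccc(Cc2ccccc2OCc2ccccc2)cc1 | intermediate
7 | 6-acetyl-4-(dimethylaminomethyl)-5-hydroxy-3-methoxy-2-methylidenecyclohexa-3,5-dien-1-one (first ortho-quinone methide) | CC(=O)C1=C(O)C(CN(C)C)=C(OC)C(=C)C1=O | intermediate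
8 | 2',6'-dihydroxy-4'-methoxy-3'-(dimethylaminomethyl)-5'-[2-hydroxy-5-(2-benzyloxybenzyl)benzyl]acetophenone | CC(=O)c1c(O)c(CN(C)C)c(OC)c(Cc2cc(Cc3ccccc3OCc3ccccc3)ccc2O)c1O | intermediate
9 | 6-acetyl-5-hydroxy-4-[2-hydroxy-5-(2-benzyloxybenzyl)benzyl]-3-methoxy-2-methylidenecyclohexa-3,5-dien-1-one (second ortho-quinone methide) | CC(=O)C1=C(O)C(Cc2cc(Cc3ccccc3OCc3ccccc3)ccc2O)=C(OC)C(=C)C1=O | intermediate
10 | 2',6'-dihydroxy-4'-methoxy-3',5'-bis[2-hydroxy-5-(2-benzyloxybenzyl)benzyl]acetophenone | CC(=O)c1c(O)c(Cc2cc(Cc3ccccc3OCc3ccccc3)ccc2O)c(OC)c(Cc2cc(Cc3ccccc3OCc3ccccc3)ccc2O)c1O | intermediate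
11 | (E)-3-(dimethylamino)-1-{2,6-dihydroxy-4-methoxy-3,5-bis[2-hydroxy-5-(2-benzyloxybenzyl)benzyl]phenyl}prop-2-en-1-one | CN(C)/C=C/C(=O)c1c(O)c(Cc2cc(Cc3ccccc3OCc3ccccc3)ccc2O)c(OC)c(Cc2cc(Cc3ccccc3OCc3ccccc3)ccc2O)c1O | intermediate
12 | 5-hydroxy-7-methoxy-6,8-bis[2-hydroxy-5-(2-benzyloxybenzyl)benzyl]-4H-chromen-4-one | COc1c(Cc2cc(Cc3ccccc3OCc3ccccc3)ccc2O)c(O)c2c(c1Cc1cc(Cc3ccccc3OCc3ccccc3)ccc1O)OC=CC2=O | intermediate
13 | phenylboronic acid | OB(O)c1ccccc1 | starting material
14 | (2S)-5-hydroxy-7-methoxy-6,8-bis[2-hydroxy-5-(2-benzyloxybenzyl)benzyl]-2-phenylchroman-4-one | COc1c(Cc2cc(Cc3ccccc3OCc3ccccc3)ccc2O)c(O)c2c(c1Cc1cc(Cc3ccccc3OCc3ccccc3)ccc1O)O[C@H](c1ccccc1)CC2=O | intermediate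
15 | 5''-(2''''-hydroxybenzyl)uvarinol, (2S)-5-hydroxy-7-methoxy-6,8-bis[2-hydroxy-5-(2-hydroxybenzyl)benzyl]-2-phenylchroman-4-one | COc1c(Cc2cc(Cc3ccccc3O)ccc2O)c(O)c2c(c1Cc1cc(Cc3ccccc3O)ccc1O)O[C@H](c1ccccc1)CC2=O | target

## Step count and least certain steps

Total step count: 6. Longest linear sequence: 5 steps (1 → 2 → 10 → 12 → 14 → 15; the branch from 3 through 5 has the same length).

**Step 3 (key step).**
- Risk: amine loss from the doubly deprotonated ring A may be slow, because the dimethylamino group is a poor leaving group and the second phenolate lowers the electrophilic drive. Once a quinone methide is present it may also be consumed by O-alkylation, by dimerisation, or by bridging through the second ortho carbon of an arm phenol that is already attached. The magnesium salts may aggregate and come out of toluene.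
- Fallback, from 2 back to 10: treatment of 2 with MeI in acetone at rt should quaternise both amines to the bis(trimethylammonium) diiodide F1. F1, added to an excess of 6 in toluene containing a little THF at rt to 60 °C, loses trimethylamine from the phenolate far more readily. The quinone methides are then released at a temperature where their side reactions are slower, and the same ortho C-alkylation returns to 10.

**Step 5.**
- Risk: turnover may be poor if the cationic palladium is bound by the three free phenols or crowded by the C8 arm, facial selectivity on this heavily substituted chromone may be low, and ring C may open and reclose with erosion of the enantiomeric purity.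
- Fallback, from 10 back to 14: Claisen–Schmidt condensation of 10 with benzaldehyde (KOH, EtOH, rt) should give the chalcone F2. Heating F2 with NaOAc in EtOH closes ring C to the racemic flavanone F3. Preparative chromatography of F3 on a chiral stationary phase gives 14, and the (2R)-enantiomer F4 is returned to F3 by brief treatment with base.

**Step 4.**
- Risk: methyl transfer from the amide acetal to the phenols would add unwanted O-methyl groups, and consumption of the acetal by the four acidic hydroxyls may leave the condensation incomplete.
- Fallback, from 10 back to 12: Claisen formylation of 10 with ethyl formate and excess NaH in THF, followed by acidic quench, should give the 2-hydroxychroman-4-one F5. F5 dehydrates to 12 on warming with HCl in AcOH. No methylating species is present at any point.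

**Step 6.**
- Risk: over-reduction, either by hydrogenolysis of the benzylic C2–O1 bond, which opens ring C to a dihydrochalcone, or by reduction of the aryl ketone.
- Fallback, from 14 directly to 15: Lewis-acid dealkylation with BCl3 and pentamethylbenzene as cation scavenger in CH2Cl2 at −78 °C removes the benzyl groups without hydrogen. The C7 methyl ether, which is not chelated to the carbonyl, should survive. This fallback makes no new compound (F0).

**Step 2.**
- Risk: competing O-benzylation of the phenolate of 4 by the activated bromide 3, and solvolysis of 3 in the aqueous base.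
- Fallback, from 3 back to 5: coupling of 3 with 4-(tert-butyldimethylsilyloxy)phenylboronic acid under Pd(PPh3)4 and K3PO4 in toluene should give the silyl ether F6. F6 is cleaved with Bu4NF in THF to 5.

## Further compounds

F1 | step 3 | 2',6'-dihydroxy-4'-methoxy-3',5'-bis(trimethylammoniomethyl)acetophenone diiodide | CC(=O)c1c(O)c(C[N+](C)(C)C)c(OC)c(C[N+](C)(C)C)c1O.[I-].[I-]
F2 | step 5 | (E)-2',6'-dihydroxy-4'-methoxy-3',5'-bis[2-hydroxy-5-(2-benzyloxybenzyl)benzyl]chalcone | O=C(/C=C/c1ccccc1)c1c(O)c(Cc2cc(Cc3ccccc3OCc3ccccc3)ccc2O)c(OC)c(Cc2cc(Cc3ccccc3OCc3ccccc3)ccc2O)c1O
F3 | step 5 | racemic 5-hydroxy-7-methoxy-6,8-bis[2-hydroxy-5-(2-benzyloxybenzyl)benzyl]-2-phenylchroman-4-one | COc1c(Cc2cc(Cc3ccccc3OCc3ccccc3)ccc2O)c(O)c2c(c1Cc1cc(Cc3ccccc3OCc3ccccc3)ccc1O)OC(c1ccccc1)CC2=O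
F4 | step 5 | (2R)-5-hydroxy-7-methoxy-6,8-bis[2-hydroxy-5-(2-benzyloxybenzyl)benzyl]-2-phenylchroman-4-one | COc1c(Cc2cc(Cc3ccccc3OCc3ccccc3)ccc2O)c(O)c2c(c1Cc1cc(Cc3ccccc3OCc3ccccc3)ccc1O)O[C@@H](c1ccccc1)CC2=O
F5 | step 4 | 2,5-dihydroxy-7-methoxy-6,8-bis[2-hydroxy-5-(2-benzyloxybenzyl)benzyl]chroman-4-one (racemic hemiacetal) | COc1c(Cc2cc(Cc3ccccc3OCc3ccccc3)ccc2O)c(O)c2c(c1Cc1cc(Cc3ccccc3OCc3ccccc3)ccc1O)OC(O)CC2=O
F0 | step 6 | none | none
F6 | step 2 | tert-butyl[4-(2-benzyloxybenzyl)phenoxy]dimethylsilane | CC(C)(C)[Si](C)(C)Oc1ccc(Cc2ccccc2OCc2ccccc2)cc1
A1 | alternative 1 | (2S)-6,8-bis(5-bromo-2-methoxymethoxybenzyl)-5-hydroxy-7-methoxy-2-phenylchroman-4-one | COc1c(Cc2cc(Br)ccc2OCOC)c(O)c2c(c1Cc1cc(Br)ccc1OCOC)O[C@H](c1ccccc1)CC2=O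
A2 | alternative 1 | 2-(methoxymethoxy)benzyl chloride | COCOc1ccccc1CCl
A3 | alternative 1 | (2S)-5-hydroxy-7-methoxy-6,8-bis[2-methoxymethoxy-5-(2-methoxymethoxybenzyl)benzyl]-2-phenylchroman-4-one | COc1c(Cc3cc(Cc4ccccc4OCOC)ccc3OCOC)c(O)c2c(c1Cc5cc(Cc6ccccc6OCOC)ccc5OCOC)O[C@H](c7ccccc7)CC2=O
A4 | alternative 2 | 4-methoxy-3,5-bis[2-benzyloxy-5-(2-benzyloxybenzyl)benzyl]-6-[(E)-2-oxo-4-phenylbut-3-enyl]-2H-pyran-2-one | O=C1OC(CC(=O)/C=C/c2ccccc2)=C(Cc2cc(Cc3ccccc3OCc3ccccc3)ccc2OCc2ccccc2)C(OC)=C1Cc1cc(Cc2ccccc2OCc2ccccc2)ccc1OCc1ccccc1
A5 | alternative 2 | (E)-2',6'-dihydroxy-4'-methoxy-3',5'-bis[2-benzyloxy-5-(2-benzyloxybenzyl)benzyl]chalcone | COc1c(Cc2cc(Cc3ccccc3OCc3ccccc3)ccc2OCc2ccccc2)c(O)c(C(=O)/C=C/c2ccccc2)c(O)c1Cc1cc(Cc2ccccc2OCc2ccccc2)ccc1OCc1ccccc1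
A6 | alternative 3 | 2-[2-benzyloxy-5-(2-benzyloxybenzyl)benzyl]-3-(triisopropylsilyloxy)cyclobut-2-en-1-one | O=C1CC(O[Si](C(C)C)(C(C)C)C(C)C)=C1Cc1cc(Cc2ccccc2OCc2ccccc2)ccc1OCc1ccccc1
A7 | alternative 3 | 1-methoxy-3-[2-benzyloxy-5-(2-benzyloxybenzyl)phenyl]prop-1-yne | COC#CCc1cc(Cc2ccccc2OCc2ccccc2)ccc1OCc1ccccc1
A8 | alternative 3 | 3-methoxy-2,4-bis[2-benzyloxy-5-(2-benzyloxybenzyl)benzyl]-5-(triisopropylsilyloxy)phenol | COc1c(Cc2cc(Cc3ccccc3OCc3ccccc3)ccc2OCc2ccccc2)c(O)cc(O[Si](C(C)C)(C(C)C)C(C)C)c1Cc1cc(Cc2ccccc2OCc2ccccc2)ccc1OCc1ccccc1
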